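**Retrosynthetic overview**
1. Target 17 ← selective acetylation of the C8 hydroxyl of cis-diol 16.
2. Ring A (pyran) and C8/C8a ← hydroxymethylation of ene-dione 13 at C8a, 6-endo oxa-Michael closure onto the ynenone, then hydride reduction of the C8 ketone.
3. Ring B (six-membered, C7 carbinol) ← 1,2-acyl shift (α-ketol) ring expansion of the 5-acetyl-5-hydroxycyclopentenone 12, itself set by catalytic asymmetric hydroxylation of β-diketone 11. Ring B is formed first, ring A second.
4. 11 ← C-acetylation of 2-chloro-3-alkynylcyclopentenone 9 ← acetylide addition/carbonyl transposition on chlorinated 3-methoxycyclopentenone 7 with dienyne 5.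
5. 5 ← (R)-2-methylbutan-1-ol by oxidation/Wittig and Horner–Wadsworth–Emmons olefination.

Assumption: (R)-2-methylbutan-1-ol is bought in high enantiomeric purity. Core atoms are referred to by isochromene numbering (C1, O2, C3, C4, C4a, C5–C8, C8a) throughout. The route is a paper design and has not been run.

**Step 1**
Reactants: 1 (R)-2-methylbutan-1-ol
Product: 3 (2E,4R)-2,4-dimethylhex-2-enal, via aldehyde 2 (not isolated)
Conditions: TEMPO (10 mol %), PhI(OAc)2 (1.1 eq), ClCH2CH2Cl, 23 °C; then Ph3P=C(Me)CHO (1.1 eq), 70 °C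
Reagents that add atoms: 2-(triphenylphosphoranylidene)propanal, CC(C=O)=P(c1ccccc1)(c1ccccc1)c1ccccc1
Why: The nitroxyl-catalysed oxidation stops at the α-branched aldehyde, which is trapped in the same flask by the stabilised formyl ylide in an E-selective Wittig olefination, so the volatile, epimerisable aldehyde is never handled and the (R) centre of 1 is carried through unchanged.

**Step 2**
Reactants: 3 (2E,4R)-2,4-dimethylhex-2-enal
Product: 5 (3E,5E,7R)-5,7-dimethylnona-3,5-dien-1-yne, via silyl dienyne 4 (not isolated)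
Conditions: (EtO)2P(O)CH2C≡CSiMe3, LiN(SiMe3)2, THF, −78 → 0 °C; then K2CO3 (0.2 eq), MeOH, 23 °C
Reagents that add atoms: diethyl [3-(trimethylsilyl)prop-2-yn-1-yl]phosphonate, CCOP(=O)(CC#C[Si](C)(C)C)OCC
Why: Horner–Wadsworth–Emmons olefination with the silyl-propargyl phosphonate gives the (E)-enyne with high trans selectivity, and mild methanolysis of the C–Si bond then frees the terminal alkyne without touching the diene or the allylic stereocentre.

**Step 3**
Reactants: 6 3-methoxycyclopent-2-en-1-one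
Product: 7 2-chloro-3-methoxycyclopent-2-en-1-one
Conditions: NCS (1.05 eq), CH2Cl2, 0 → 23 °C
Reagents that add atoms: N-chlorosuccinimide, O=C1CCC(=O)N1Cl
Why: Electrophilic α-chlorination of a vinylogous ester occurs only at the enol-ether-activated C2, so the future C5 chlorine is installed regiospecifically before any sensitive group is present.

**Step 4**
Reactants: 5 (3E,5E,7R)-5,7-dimethylnona-3,5-dien-1-yne; 7 2-chloro-3-methoxycyclopent-2-en-1-one
Product: 9 2-chloro-3-[(3E,5E,7R)-5,7-dimethylnona-3,5-dien-1-yn-1-yl]cyclopent-2-en-1-one, via carbinol adduct 8 (not isolated)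
Conditions: 5, n-BuLi, THF, −78 °C; then 7, −78 → 0 °C; then 1 M HCl, 23 °C
Reagents that add atoms: water, O
Why: Stork–Danheiser alkynylation/transposition: the lithium acetylide adds 1,2 to the vinylogous ester carbonyl and acid hydrolysis of the methoxy-stabilised allyl cation moves the carbonyl, giving the 3-alkynyl enone whose alkyne carbons are the future C3 and C4.

**Step 5**
Reactants: 9 2-chloro-3-[(3E,5E,7R)-5,7-dimethylnona-3,5-dien-1-yn-1-yl]cyclopent-2-en-1-one
Product: 11 5-acetyl-2-chloro-3-[(3E,5E,7R)-5,7-dimethylnona-3,5-dien-1-yn-1-yl]cyclopent-2-en-1-one, via hemiaminal lithium salt 10 (not isolated)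
Conditions: LiN(i-Pr)2 (1.1 eq), THF, −78 °C; then MeC(O)N(OMe)Me, −78 → −20 °C; then 1 M HCl
Reagents that add atoms: N-methoxy-N-methylacetamide, CC(=O)N(C)OC
Why: Kinetic deprotonation by the hindered amide takes the α′-proton (future C8) and not the γ-proton, and Claisen-type C-acylation with the Weinreb amide stops at the chelated tetrahedral adduct until work-up, so neither O-acylation nor proton exchange with the acidic β-diketone product interferes.

**Step 6**
Reactants: 11 5-acetyl-2-chloro-3-[(3E,5E,7R)-5,7-dimethylnona-3,5-dien-1-yn-1-yl]cyclopent-2-en-1-one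
Product: 13 (2R)-4-chloro-5-[(3E,5E,7R)-5,7-dimethylnona-3,5-dien-1-yn-1-yl]-2-hydroxy-2-methylcyclohex-4-ene-1,3-dione, via hydroxy diketone 12 (not isolated)
Conditions: Cu(OTf)2 (10 mol %), (S,S)-t-Bu-box (11 mol %), 3-phenyl-2-(phenylsulfonyl)oxaziridine (1.2 eq), 4 Å MS, CH2Cl2, −20 °C; then i-Pr2NEt (0.2 eq), 23 °C
Reagents that add atoms: 3-phenyl-2-(phenylsulfonyl)oxaziridine, O=S(=O)(N1OC1c1ccccc1)c1ccccc1
Why: Proposed new method: a divalent-copper bisoxazoline complex binds the β-diketonate and the oxaziridine transfers oxygen to one enolate face to give the (S)-carbinol 12, whose copper alkoxide–acetyl chelate then undergoes a suprafacial 1,2-shift of the ring acyl carbon from the carbinol carbon to the acetyl carbon (α-ketol rearrangement with five-to-six ring expansion), which forms ring B, turns the acetyl group into the C7 methyl carbinol and relays the carbinol configuration into (7R), driven by relief of cyclopentenone strain and by the doubly activated CH2 of 13; the closest known reactions are copper- or nickel-bisoxazoline-catalysed α-hydroxylations of β-keto esters with oxaziridines and Lewis-acid- or base-induced α-ketol ring expansions of 1-acylcycloalkanols, whereas the tandem use on a 2-acylcyclopentenone and the chirality relay are untested, and the ligand antipode is used if the observed sense is opposite.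

**Step 7**
Reactants: 13 (2R)-4-chloro-5-[(3E,5E,7R)-5,7-dimethylnona-3,5-dien-1-yn-1-yl]-2-hydroxy-2-methylcyclohex-4-ene-1,3-dione
Product: 16 (7R,8R,8aR)-5-chloro-3-[(1E,3E,5R)-3,5-dimethylhepta-1,3-dien-1-yl]-7,8-dihydroxy-7-methyl-1,7,8,8a-tetrahydro-6H-isochromen-6-one, via hydroxymethyl dione 14 (not isolated), via bicyclic ketone 15 (not isolated)
Conditions: HCHO (1.1 eq, THF solution), Et3N (0.3 eq), THF, −20 → 0 °C; then MeOH, NaBH4 (1.5 eq), −78 °C
Reagents that add atoms: formaldehyde, C=O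
Why: Amine-catalysed aldol addition of the doubly activated C8a–H to formaldehyde is followed by 6-endo-dig oxa-Michael addition of the new primary alkoxide to the ynenone (closing ring A with the 3,4-double bond), and NaBH4 then reduces only the saturated C8 ketone by axial attack anti to the C7–O bond (polar Felkin–Anh) on the rapidly epimerising C8a epimer that keeps C1 equatorial, which sets (8R) cis to the C7 hydroxyl and (8aR) with H8 and H8a trans-diaxial.

**Step 8**
Reactants: 16 (7R,8R,8aR)-5-chloro-3-[(1E,3E,5R)-3,5-dimethylhepta-1,3-dien-1-yl]-7,8-dihydroxy-7-methyl-1,7,8,8a-tetrahydro-6H-isochromen-6-one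
Product: 17 (7R,8R,8aR)-5-chloro-3-[(1E,3E,5R)-3,5-dimethylhepta-1,3-dien-1-yl]-7-hydroxy-7-methyl-6-oxo-6,7,8,8a-tetrahydro-1H-isochromen-8-yl acetate
Conditions: Ac2O (1.2 eq), pyridine, DMAP (5 mol %), CH2Cl2, 0 °C
Reagents that add atoms: acetic anhydride, CC(=O)OC(C)=O
Why: Under DMAP-catalysed esterification the secondary C8 hydroxyl is acylated far faster than the hindered tertiary C7 hydroxyl, so one equivalent of anhydride gives the monoacetate without protection.

**Compound list**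
1 | (R)-2-methylbutan-1-ol | CC[C@@H](C)CO | starting material
2 | (R)-2-methylbutanal | CC[C@@H](C)C=O | intermediate
3 | (2E,4R)-2,4-dimethylhex-2-enal | CC[C@@H](C)/C=C(C)/C=O | intermediate
4 | trimethyl[(3E,5E,7R)-5,7-dimethylnona-3,5-dien-1-yn-1-yl]silane | CC[C@@H](C)/C=C(C)/C=C/C#C[Si](C)(C)C | intermediate
5 | (3E,5E,7R)-5,7-dimethylnona-3,5-dien-1-yne | CC[C@@H](C)/C=C(C)/C=C/C#C | intermediate
6 | 3-methoxycyclopent-2-en-1-one | COC1=CC(=O)CC1 | starting material
7 | 2-chloro-3-methoxycyclopent-2-en-1-one | COC1=C(Cl)C(=O)CC1 | intermediate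
8 | 2-chloro-1-[(3E,5E,7R)-5,7-dimethylnona-3,5-dien-1-yn-1-yl]-3-methoxycyclopent-2-en-1-ol (both carbinol epimers) | CC[C@@H](C)/C=C(C)/C=C/C#CC1(O)CCC(OC)=C1Cl | intermediate
9 | 2-chloro-3-[(3E,5E,7R)-5,7-dimethylnona-3,5-dien-1-yn-1-yl]cyclopent-2-en-1-one | CC[C@@H](C)/C=C(C)/C=C/C#CC1=C(Cl)C(=O)CC1 | intermediate
10 | lithium 1-{3-chloro-4-[(3E,5E,7R)-5,7-dimethylnona-3,5-dien-1-yn-1-yl]-2-oxocyclopent-3-en-1-yl}-1-[methoxy(methyl)amino]ethan-1-olate | CC[C@@H](C)/C=C(C)/C=C/C#CC1=C(Cl)C(=O)C(C1)C(C)(O[Li])N(C)OC | intermediate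
11 | 5-acetyl-2-chloro-3-[(3E,5E,7R)-5,7-dimethylnona-3,5-dien-1-yn-1-yl]cyclopent-2-en-1-one (C5 epimers, largely enolised) | CC[C@@H](C)/C=C(C)/C=C/C#CC1=C(Cl)C(=O)C(C(C)=O)C1 | intermediate
12 | (5S)-5-acetyl-2-chloro-3-[(3E,5E,7R)-5,7-dimethylnona-3,5-dien-1-yn-1-yl]-5-hydroxycyclopent-2-en-1-one | CC[C@@H](C)/C=C(C)/C=C/C#CC1=C(Cl)C(=O)[C@@](O)(C(C)=O)C1 | intermediate
13 | (2R)-4-chloro-5-[(3E,5E,7R)-5,7-dimethylnona-3,5-dien-1-yn-1-yl]-2-hydroxy-2-methylcyclohex-4-ene-1,3-dione | CC[C@@H](C)/C=C(C)/C=C/C#CC1=C(Cl)C(=O)[C@](C)(O)C(=O)C1 | intermediate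
14 | (2R)-4-chloro-5-[(3E,5E,7R)-5,7-dimethylnona-3,5-dien-1-yn-1-yl]-2-hydroxy-6-(hydroxymethyl)-2-methylcyclohex-4-ene-1,3-dione (C6 epimers) | CC[C@@H](C)/C=C(C)/C=C/C#CC1=C(Cl)C(=O)[C@](C)(O)C(=O)C1CO | intermediate
15 | (7R,8aR)-5-chloro-3-[(1E,3E,5R)-3,5-dimethylhepta-1,3-dien-1-yl]-7-hydroxy-7-methyl-1H-isochromene-6,8(7H,8aH)-dione (C8a epimerises; reacting epimer shown) | CC[C@@H](C)/C=C(C)/C=C/C1=CC2=C(Cl)C(=O)[C@](C)(O)C(=O)[C@H]2CO1 | intermediate
16 | (7R,8R,8aR)-5-chloro-3-[(1E,3E,5R)-3,5-dimethylhepta-1,3-dien-1-yl]-7,8-dihydroxy-7-methyl-1,7,8,8a-tetrahydro-6H-isochromen-6-one | CC[C@@H](C)/C=C(C)/C=C/C1=CC2=C(Cl)C(=O)[C@](C)(O)[C@H](O)[C@H]2CO1 | intermediate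
17 | (7R,8R,8aR)-5-chloro-3-[(1E,3E,5R)-3,5-dimethylhepta-1,3-dien-1-yl]-7-hydroxy-7-methyl-6-oxo-6,7,8,8a-tetrahydro-1H-isochromen-8-yl acetate | CC[C@@H](C)/C=C(C)/C=C/C1=CC2=C(Cl)C(=O)[C@](C)(O)[C@H](OC(C)=O)[C@H]2CO1 | target

**Step count**
Total: 8 steps. Longest linear sequence: 7 steps (1, 2, 4, 5, 6, 7, 8) from alcohol 1; the core branch from 6 is 6 steps.

**Three steps most likely to fail**

Step 6 (the proposed new step). Risks are low enantioselectivity in the hydroxylation, a sluggish or non-stereospecific acyl shift, and competing migration of the ring CH2. The fallback sets out from 11 and uses known chemistry in discrete operations. Hydroxylation of the enolised β-diketone with dimethyldioxirane in acetone at −20 °C gives, after isolation, the racemic tertiary alcohol 5-acetyl-2-chloro-3-[(3E,5E,7R)-5,7-dimethylnona-3,5-dien-1-yn-1-yl]-5-hydroxycyclopent-2-en-1-one F1. A classical base- or Lewis-acid-mediated α-ketol rearrangement (Et3N in CH2Cl2, or Al(Ot-Bu)3 in toluene) then gives 13 together with its C2 epimer (2S)-4-chloro-5-[(3E,5E,7R)-5,7-dimethylnona-3,5-dien-1-yn-1-yl]-2-hydroxy-2-methylcyclohex-4-ene-1,3-dione F2. The two are diastereomers because of the side-chain centre and are separated by preparative chromatography on a chiral stationary phase. The fallback comes back to the route at 13, with stereocontrol by separation in place of asymmetric catalysis.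

Step 7. Risks are double hydroxymethylation at C8a, base-induced opening of the β-alkoxy ketone 15, and the wrong face in the C8 reduction if hydrogen-bond or chelate control overrides the Felkin–Anh preference. If only the C8a epimer is formed, brief DBU treatment of 16 should equilibrate it to the diequatorial arrangement. The fallback sets out from 13 and replaces the cascade by a protected, stepwise sequence:
- Et3SiOTf/Et3N gives the bis-silyl dienol ether (6R)-2-chloro-3-[(3E,5E,7R)-5,7-dimethylnona-3,5-dien-1-yn-1-yl]-6-methyl-5,6-bis(triethylsilyloxy)cyclohexa-2,4-dien-1-one F3.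
- Sc(OTf)3-catalysed aqueous Mukaiyama hydroxymethylation with HCHO gives the mono-adduct (2R)-4-chloro-5-[(3E,5E,7R)-5,7-dimethylnona-3,5-dien-1-yn-1-yl]-6-(hydroxymethyl)-2-methyl-2-(triethylsilyloxy)cyclohex-4-ene-1,3-dione F4.
- Catalytic Et3N closes ring A to (7R,8aR)-5-chloro-3-[(1E,3E,5R)-3,5-dimethylhepta-1,3-dien-1-yl]-7-methyl-7-(triethylsilyloxy)-1H-isochromene-6,8(7H,8aH)-dione F5.
- NaBH4 in MeOH at −78 °C, now with a non-chelating α-silyloxy group, gives (7R,8R,8aR)-5-chloro-3-[(1E,3E,5R)-3,5-dimethylhepta-1,3-dien-1-yl]-8-hydroxy-7-methyl-7-(triethylsilyloxy)-1,7,8,8a-tetrahydro-6H-isochromen-6-one F6.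
- HF·pyridine removes the silyl ether.

The fallback comes back to the route at 16.

Step 5. Risks are γ- in place of α′-deprotonation of the alkynyl enone and low conversion of the enolate with the amide. The fallback sets out from 9 and builds the acetyl group in two known operations. Aldol addition of the LiN(i-Pr)2-derived enolate to acetaldehyde at −78 °C gives 2-chloro-3-[(3E,5E,7R)-5,7-dimethylnona-3,5-dien-1-yn-1-yl]-5-(1-hydroxyethyl)cyclopent-2-en-1-one F7. Dess–Martin periodinane oxidation of the secondary alcohol then gives the β-diketone, and the fallback comes back to the route at 11.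

**Further compounds**
F1 | step 6 | 5-acetyl-2-chloro-3-[(3E,5E,7R)-5,7-dimethylnona-3,5-dien-1-yn-1-yl]-5-hydroxycyclopent-2-en-1-one (both C5 epimers) | CC[C@@H](C)/C=C(C)/C=C/C#CC1=C(Cl)C(=O)C(O)(C(C)=O)C1
F2 | step 6 | (2S)-4-chloro-5-[(3E,5E,7R)-5,7-dimethylnona-3,5-dien-1-yn-1-yl]-2-hydroxy-2-methylcyclohex-4-ene-1,3-dione | CC[C@@H](C)/C=C(C)/C=C/C#CC1=C(Cl)C(=O)[C@@](C)(O)C(=O)C1
F3 | step 7 | (6R)-2-chloro-3-[(3E,5E,7R)-5,7-dimethylnona-3,5-dien-1-yn-1-yl]-6-methyl-5,6-bis(triethylsilyloxy)cyclohexa-2,4-dien-1-one | CC[C@@H](C)/C=C(C)/C=C/C#CC1=C(Cl)C(=O)[C@](C)(O[Si](CC)(CC)CC)C(O[Si](CC)(CC)CC)=C1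
F4 | step 7 | (2R)-4-chloro-5-[(3E,5E,7R)-5,7-dimethylnona-3,5-dien-1-yn-1-yl]-6-(hydroxymethyl)-2-methyl-2-(triethylsilyloxy)cyclohex-4-ene-1,3-dione (C6 epimers) | CC[C@@H](C)/C=C(C)/C=C/C#CC1=C(Cl)C(=O)[C@](C)(O[Si](CC)(CC)CC)C(=O)C1CO
F5 | step 7 | (7R,8aR)-5-chloro-3-[(1E,3E,5R)-3,5-dimethylhepta-1,3-dien-1-yl]-7-methyl-7-(triethylsilyloxy)-1H-isochromene-6,8(7H,8aH)-dione | CC[C@@H](C)/C=C(C)/C=C/C1=CC2=C(Cl)C(=O)[C@](C)(O[Si](CC)(CC)CC)C(=O)[C@H]2CO1
F6 | step 7 | (7R,8R,8aR)-5-chloro-3-[(1E,3E,5R)-3,5-dimethylhepta-1,3-dien-1-yl]-8-hydroxy-7-methyl-7-(triethylsilyloxy)-1,7,8,8a-tetrahydro-6H-isochromen-6-one | CC[C@@H](C)/C=C(C)/C=C/C1=CC2=C(Cl)C(=O)[C@](C)(O[Si](CC)(CC)CC)[C@H](O)[C@H]2CO1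
F7 | step 5 | 2-chloro-3-[(3E,5E,7R)-5,7-dimethylnona-3,5-dien-1-yn-1-yl]-5-(1-hydroxyethyl)cyclopent-2-en-1-one (diastereomer mixture) | CC[C@@H](C)/C=C(C)/C=C/C#CC1=C(Cl)C(=O)C(C(C)O)C1
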